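**Strategy.** Each 2-aryl-3-(hydroxymethyl)dihydrofuran of the target (O1–C2–C3 fused to ring B at C3a/C7a, and its primed twin on ring C) is read as a 2-arylchroman-4-one that has pushed one ring carbon outside the ring. The exocyclic C9 (C9′) is the former carbonyl carbon, and C2 (C2′) is the only stereocentre the six-membered ring must carry. The precursor is therefore a (2R,2′R) bis-flavanone, built by two catalyst-controlled aryl additions to one bromochromone, with ring A masked as a pivalate and ring C bearing bromine. One oxidation with trivalent iodine then shifts each fused arene carbon from C9 to C3, forming C3–C3a and C3′–C3a′, both dihydrofurans and both trans C2/C3 pairs at once.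

Key step: step 9

Remark on stereochemistry: the (S) ligand is written for steps 5 and 8 on the expectation, by analogy with β-substituted cyclic enones, that it delivers the aryl group to the chromone face giving the (2R) flavanone; if the sense is opposite, the (R) ligand is used and nothing else changes.

Remark on design: ring A is an aryl ester from the start (a weaker donor than any ether, stable to acid and orthoformate, removed in the last reduction), and ring C keeps bromine rather than an alkene until after the oxidation, so trivalent iodine meets only the two enol ethers.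

Step 1
Reactants: 1 1-(2-hydroxy-3-methoxyphenyl)ethanone
Product: 2 1-(5-bromo-2-hydroxy-3-methoxyphenyl)ethanone
Conditions: NBS, MeCN, 0 °C to rt
Reagents that add atoms: N-bromosuccinimide, O=C1CCC(=O)N1Br
Why: Electrophilic aromatic bromination, in which the phenol directs to its only free para position C5 (both ortho positions are substituted) and the polar, non-radical medium leaves the acetyl group alone.

Step 2
Reactants: 2 1-(5-bromo-2-hydroxy-3-methoxyphenyl)ethanone
Product: 4 6-bromo-8-methoxy-4H-chromen-4-one, via enaminone 3 (not isolated)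
Conditions: Me2NCH(OMe)2, toluene, 100 °C; then conc. HCl, CH2Cl2, 40 °C
Reagents that add atoms: N,N-dimethylformamide dimethyl acetal, COC(OC)N(C)C
Why: Enaminone condensation of the methyl ketone with the amide acetal, then acid-promoted 6-endo addition of the phenol and loss of dimethylamine, the standard chromone synthesis from 2-hydroxyacetophenones.

Step 3
Reactants: 5 2-methoxy-4-(4,4,5,5-tetramethyl-1,3,2-dioxaborolan-2-yl)phenol
Product: 6 2-methoxy-4-(4,4,5,5-tetramethyl-1,3,2-dioxaborolan-2-yl)phenyl pivalate
Conditions: PivCl, Et3N, DMAP (cat.), CH2Cl2, 0 °C to rt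
Reagents that add atoms: pivaloyl chloride, CC(C)(C)C(=O)Cl
Why: DMAP-catalysed O-acylation of the phenol, to which the pinacol boronate is inert.

Step 4
Reactants: 6 2-methoxy-4-(4,4,5,5-tetramethyl-1,3,2-dioxaborolan-2-yl)phenyl pivalate
Product: 7 [3-methoxy-4-(pivaloyloxy)phenyl]boronic acid
Conditions: NaIO4, NH4OAc, acetone/H2O, rt
Reagents that add atoms: water, O
Why: Oxidative cleavage of the pinacol by periodate drives boronate hydrolysis to the free boronic acid, which is taken to transmetalate to divalent palladium much faster than the pinacol ester, while the hindered aryl ester is stable at this near-neutral pH.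

Step 5
Reactants: 4 6-bromo-8-methoxy-4H-chromen-4-one; 7 [3-methoxy-4-(pivaloyloxy)phenyl]boronic acid (excess)
Product: 8 4-[(2R)-6-bromo-8-methoxy-4-oxochroman-2-yl]-2-methoxyphenyl pivalate
Conditions: Pd(OCOCF3)2 (5 mol %), (S)-4-tert-butyl-2-(pyridin-2-yl)-4,5-dihydrooxazole (6 mol %), NH4PF6, H2O (5 equiv), ClCH2CH2Cl, 60 °C
Reagents that add atoms: none
Why: Enantioselective conjugate addition of an arylboronic acid to a chromone under cationic divalent palladium/pyridine-oxazoline catalysis (transmetalation, insertion of C2=C3 into the aryl–palladium bond on the face fixed by the tert-butyl group of the ligand, which sets C2 as R, then protonolysis of the palladium enolate), a cycle that never passes through zerovalent palladium, so the aryl bromide should survive.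

Step 6
Reactants: 8 4-[(2R)-6-bromo-8-methoxy-4-oxochroman-2-yl]-2-methoxyphenyl pivalate; 9 bis(pinacolato)diboron
Product: 10 2-methoxy-4-[(2R)-8-methoxy-4-oxo-6-(4,4,5,5-tetramethyl-1,3,2-dioxaborolan-2-yl)chroman-2-yl]phenyl pivalate
Conditions: PdCl2(dppf) (cat.), KOAc, 1,4-dioxane, 80 °C
Reagents that add atoms: bis(pinacolato)diboron (9), CC1(C)OB(OC1(C)C)B1OC(C)(C)C(C)(C)O1
Why: Miyaura borylation of the aryl bromide through zerovalent palladium, with acetate as the only base, which is too weak to enolise the ketone or open the pyranone at a useful rate, so C2 should be preserved.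

Step 7
Reactants: 10 2-methoxy-4-[(2R)-8-methoxy-4-oxo-6-(4,4,5,5-tetramethyl-1,3,2-dioxaborolan-2-yl)chroman-2-yl]phenyl pivalate
Product: 11 [(2R)-8-methoxy-2-[3-methoxy-4-(pivaloyloxy)phenyl]-4-oxochroman-6-yl]boronic acid
Conditions: NaIO4, NH4OAc, acetone/H2O, rt
Reagents that add atoms: water, O
Why: The same periodate-driven release of the free boronic acid as in step 4, under near-neutral conditions that spare the ketone, the C2 centre and the pivalate.

Step 8
Reactants: 11 [(2R)-8-methoxy-2-[3-methoxy-4-(pivaloyloxy)phenyl]-4-oxochroman-6-yl]boronic acid; 4 6-bromo-8-methoxy-4H-chromen-4-one (excess, recoverable)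
Product: 12 4-[(2R)-6-[(2R)-6-bromo-8-methoxy-4-oxochroman-2-yl]-8-methoxy-4-oxochroman-2-yl]-2-methoxyphenyl pivalate
Conditions: Pd(OCOCF3)2 (5 mol %), (S)-4-tert-butyl-2-(pyridin-2-yl)-4,5-dihydrooxazole (6 mol %), NH4PF6, H2O (5 equiv), ClCH2CH2Cl, 60 °C
Reagents that add atoms: none
Why: A second conjugate addition of the same type forms C6–C2′ and sets C2′ as R under ligand control, the remote C2 exerting no bias, and the minor C2′ epimer, being a diastereomer, should be removable by chromatography.

Step 9
Reactants: 12 4-[(2R)-6-[(2R)-6-bromo-8-methoxy-4-oxochroman-2-yl]-8-methoxy-4-oxochroman-2-yl]-2-methoxyphenyl pivalate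
Product: 14 methyl (2R,3R)-5-[(2R,3R)-5-bromo-7-methoxy-3-(methoxycarbonyl)-2,3-dihydrobenzofuran-2-yl]-7-methoxy-2-[3-methoxy-4-(pivaloyloxy)phenyl]-2,3-dihydrobenzofuran-3-carboxylate, via bis(enol ether) 13 (not isolated)
Conditions: PhI(OAc)2 (2.5 equiv), H2SO4 (cat.), HC(OMe)3, 0 °C to rt
Reagents that add atoms: trimethyl orthoformate, COC(OC)OC
Why: Acid and orthoformate convert both C4 ketones into 4-methoxy-2H-chromene enol ethers (13), each of which attacks trivalent iodine at C3 on the face away from the C2 aryl group; methanol adds to the former carbonyl carbon, and the fused arene carbon (C4a of the chromanone, C3a of the product) shifts from that carbon to C3 with loss of iodobenzene, the resulting dimethoxycarbenium ion collapsing to the methyl ester. The closest known reaction is the ring contraction of simple flavanones to trans methyl 2-aryl-2,3-dihydrobenzofuran-3-carboxylates with PhI(OAc)2 or Tl(NO3)3 in trimethyl orthoformate, here run twice in one flask. Neither dihydrofuran is closed by a cyclisation: each arises by contraction of the six-membered pyranone through a 1,2-aryl shift via a spiro phenonium ion (formally a 3-exo-tet attack of the arene on C3), which makes the C3–C3a and C3′–C3a′ bonds. C2 and C2′ are untouched and control C3 and C3′, because anti iodination followed by inversion at C3 during the shift places the ester trans to the aryl group, which is also the more stable arrangement, so any acid-mediated equilibration converges on the same (2R,3R,2′R,3′R) isomer. The step needs the fused arene carbon, activated by the ortho ring oxygen, to migrate faster than the C2 aryl group: ring A is held back by its para pivaloyloxy group, bromine keeps ring C free of an alkene that trivalent iodine could attack, and ring B, the one donor-substituted competitor at C2′, has to be outrun, which the ketal-forming orthoformate medium and low temperature are meant to secure.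

Step 10
Reactants: 14 the trans,trans bromo diester from step 9; 15 methyl acrylate
Product: 16 methyl (2R,3R)-7-methoxy-5-[(2R,3R)-7-methoxy-3-(methoxycarbonyl)-5-[(E)-3-methoxy-3-oxoprop-1-enyl]-2,3-dihydrobenzofuran-2-yl]-2-[3-methoxy-4-(pivaloyloxy)phenyl]-2,3-dihydrobenzofuran-3-carboxylate
Conditions: Pd2(dba)3 (cat.), [HP(t-Bu)3]BF4, Cy2NMe, 1,4-dioxane, rt to 50 °C
Reagents that add atoms: methyl acrylate (15), C=CC(=O)OC
Why: Mizoroki–Heck reaction of the electron-rich aryl bromide with an acrylate, giving the E cinnamate by syn insertion and syn β-hydride elimination, run with a bulky trialkylphosphine so that a hindered amine near room temperature suffices and the two base-sensitive C3 esters are spared.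

Step 11
Reactants: 16 the triester pivalate from step 10
Product: 17 4-[(2R,3S)-3-(hydroxymethyl)-5-[(2R,3S)-3-(hydroxymethyl)-5-[(E)-3-hydroxyprop-1-enyl]-7-methoxy-2,3-dihydrobenzofuran-2-yl]-7-methoxy-2,3-dihydrobenzofuran-2-yl]-2-methoxyphenol (target)
Conditions: i-Bu2AlH (excess), CH2Cl2, −78 to 0 °C; aq. potassium sodium tartrate
Reagents that add atoms: none
Why: Hydride reduction with i-Bu2AlH should take the two saturated methyl esters and, in a 1,2 sense, the cinnamate to primary alcohols and cleave the aryl pivalate to the phenol in one operation, under non-basic conditions that leave all four stereocentres and the E alkene untouched (the C3 and C3′ descriptors change from R to S only through a change of substituent priority).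

**Compound list**

1 | 1-(2-hydroxy-3-methoxyphenyl)ethanone | CC(=O)c1cccc(OC)c1O | starting material
2 | 1-(5-bromo-2-hydroxy-3-methoxyphenyl)ethanone | CC(=O)c1cc(Br)cc(OC)c1O | intermediate
3 | (E)-1-(5-bromo-2-hydroxy-3-methoxyphenyl)-3-(dimethylamino)prop-2-en-1-one | CN(C)/C=C/C(=O)c1cc(Br)cc(OC)c1O | intermediate
4 | 6-bromo-8-methoxy-4H-chromen-4-one | COc1cc(Br)cc2c1OC=CC2=O | intermediate
5 | 2-methoxy-4-(4,4,5,5-tetramethyl-1,3,2-dioxaborolan-2-yl)phenol | COc1cc(B2OC(C)(C)C(C)(C)O2)ccc1O | starting material
6 | 2-methoxy-4-(4,4,5,5-tetramethyl-1,3,2-dioxaborolan-2-yl)phenyl pivalate | COc1cc(B2OC(C)(C)C(C)(C)O2)ccc1OC(=O)C(C)(C)C | intermediate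
7 | [3-methoxy-4-(pivaloyloxy)phenyl]boronic acid | COc1cc(B(O)O)ccc1OC(=O)C(C)(C)C | intermediate
8 | 4-[(2R)-6-bromo-8-methoxy-4-oxochroman-2-yl]-2-methoxyphenyl pivalate | COc1cc([C@@H]2Oc3c(OC)cc(Br)cc3C(=O)C2)ccc1OC(=O)C(C)(C)C | intermediate
9 | bis(pinacolato)diboron | CC1(C)OB(OC1(C)C)B1OC(C)(C)C(C)(C)O1 | starting material
10 | 2-methoxy-4-[(2R)-8-methoxy-4-oxo-6-(4,4,5,5-tetramethyl-1,3,2-dioxaborolan-2-yl)chroman-2-yl]phenyl pivalate | COc1cc([C@@H]2Oc3c(OC)cc(B4OC(C)(C)C(C)(C)O4)cc3C(=O)C2)ccc1OC(=O)C(C)(C)C | intermediate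
11 | [(2R)-8-methoxy-2-[3-methoxy-4-(pivaloyloxy)phenyl]-4-oxochroman-6-yl]boronic acid | COc1cc([C@@H]2Oc3c(OC)cc(B(O)O)cc3C(=O)C2)ccc1OC(=O)C(C)(C)C | intermediate
12 | 4-[(2R)-6-[(2R)-6-bromo-8-methoxy-4-oxochroman-2-yl]-8-methoxy-4-oxochroman-2-yl]-2-methoxyphenyl pivalate | COc1cc([C@@H]2Oc3c(OC)cc([C@@H]4Oc5c(OC)cc(Br)cc5C(=O)C4)cc3C(=O)C2)ccc1OC(=O)C(C)(C)C | intermediate
13 | 4-[(2R)-6-[(2R)-6-bromo-4,8-dimethoxy-2H-chromen-2-yl]-4,8-dimethoxy-2H-chromen-2-yl]-2-methoxyphenyl pivalate | COc1cc([C@@H]2Oc3c(OC)cc([C@@H]4Oc5c(OC)cc(Br)cc5C(OC)=C4)cc3C(OC)=C2)ccc1OC(=O)C(C)(C)C | intermediate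
14 | methyl (2R,3R)-5-[(2R,3R)-5-bromo-7-methoxy-3-(methoxycarbonyl)-2,3-dihydrobenzofuran-2-yl]-7-methoxy-2-[3-methoxy-4-(pivaloyloxy)phenyl]-2,3-dihydrobenzofuran-3-carboxylate | COc1cc([C@@H]2Oc3c(OC)cc([C@@H]4Oc5c(OC)cc(Br)cc5[C@H]4C(=O)OC)cc3[C@H]2C(=O)OC)ccc1OC(=O)C(C)(C)C | intermediate
15 | methyl acrylate | C=CC(=O)OC | starting material
16 | methyl (2R,3R)-7-methoxy-5-[(2R,3R)-7-methoxy-3-(methoxycarbonyl)-5-[(E)-3-methoxy-3-oxoprop-1-enyl]-2,3-dihydrobenzofuran-2-yl]-2-[3-methoxy-4-(pivaloyloxy)phenyl]-2,3-dihydrobenzofuran-3-carboxylate | COc1cc([C@@H]2Oc3c(OC)cc([C@@H]4Oc5c(OC)cc(/C=C/C(=O)OC)cc5[C@H]4C(=O)OC)cc3[C@H]2C(=O)OC)ccc1OC(=O)C(C)(C)C | intermediate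
17 | 4-[(2R,3S)-3-(hydroxymethyl)-5-[(2R,3S)-3-(hydroxymethyl)-5-[(E)-3-hydroxyprop-1-enyl]-7-methoxy-2,3-dihydrobenzofuran-2-yl]-7-methoxy-2,3-dihydrobenzofuran-2-yl]-2-methoxyphenol | COc1cc([C@@H]2Oc3c(OC)cc([C@@H]4Oc5c(OC)cc(/C=C/CO)cc5[C@H]4CO)cc3[C@H]2CO)ccc1O | target

**Step count.** Total: 11 steps. Longest linear sequence: 9 steps (1, 2, 5, 6, 7, 8, 9, 10, 11; the branch 3, 4, 5–11 is equally long).

**Steps most likely to fail**

Step 9. The ring B aryl group on C2′ may migrate in place of the fused arene carbon, and the benzylic C2–O1 and C2′–O1′ bonds may ionise in acid and erode configuration. The fallback keeps the same skeletal change but makes it through carbenes, where only the carbonyl-bound arene carbon can shift. It sets out from 12. Condensation with tert-butoxybis(dimethylamino)methane in toluene should give the bis(3-dimethylaminomethylene) diketone F1. Diazo transfer from TsN3 onto the enaminones, with loss of the N-sulfonylformamidine, gives the bis(3-diazo) diketone F2. Irradiation in methanol then brings about a twofold Wolff rearrangement; trapping of the ketenes and protonation of C3 away from the aryl group should give mainly the cis,cis diester F3. A catalytic amount of DBU in CH2Cl2 equilibrates F3 to the trans,trans diester, and the route is rejoined at 14.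

Step 8. Slow transmetalation and protodeboronation of the advanced boronic acid, which is the limiting partner, may leave the C6–C2′ bond formed in low conversion. The fallback reverses the direction of assembly so that the valuable intermediate is always the acceptor and the boronic acid is always simple and in excess. It sets out from 4. Miyaura borylation with 9 gives 8-methoxy-6-(4,4,5,5-tetramethyl-1,3,2-dioxaborolan-2-yl)-4H-chromen-4-one F4, and NaIO4/NH4OAc releases (8-methoxy-4-oxo-4H-chromen-6-yl)boronic acid F5. Because F5 is itself an acceptor, it is added slowly to an excess of 4 under the conditions of step 5, which should give (2R)-6-bromo-8-methoxy-2-(8-methoxy-4-oxo-4H-chromen-6-yl)chroman-4-one F6. Addition of 7 (excess) to the remaining chromone of F6 under the same catalyst then sets C2, and the route is rejoined at 12.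

Step 10. The amine base may deprotonate C3 or C3′ and expel the ring oxygen, opening the dihydrofurans with loss of both centres of a ring. The fallback removes the acidic positions before any base is used. It sets out from 14. Reduction with i-Bu2AlH gives the bromo triol 4-[(2R,3S)-5-[(2R,3S)-5-bromo-3-(hydroxymethyl)-7-methoxy-2,3-dihydrobenzofuran-2-yl]-3-(hydroxymethyl)-7-methoxy-2,3-dihydrobenzofuran-2-yl]-2-methoxyphenol F7. Suzuki–Miyaura coupling of F7 with (E)-3-(4,4,5,5-tetramethyl-1,3,2-dioxaborolan-2-yl)prop-2-en-1-ol (PdCl2(dppf), K2CO3, 1,4-dioxane/H2O, 80 °C) installs the E allylic alcohol directly, and the route is rejoined at 17.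

**Further compounds**

F1 | step 9 | bis(3-dimethylaminomethylene) derivative of 12 (E enaminones, C2 and C2′ as in 12) | COc1cc([C@@H]2Oc3c(OC)cc([C@@H]4Oc5c(OC)cc(Br)cc5C(=O)/C4=C/N(C)C)cc3C(=O)/C2=C/N(C)C)ccc1OC(=O)C(C)(C)C
F2 | step 9 | bis(3-diazo) derivative of 12 (C2 and C2′ as in 12) | COc1cc([C@@H]2Oc3c(OC)cc([C@@H]4Oc5c(OC)cc(Br)cc5C(=O)C4=[N+]=[N-])cc3C(=O)C2=[N+]=[N-])ccc1OC(=O)C(C)(C)C
F3 | step 9 | cis,cis diester, the (2R,3S,2′R,3′S) epimer of 14 | COc1cc([C@@H]2Oc3c(OC)cc([C@@H]4Oc5c(OC)cc(Br)cc5[C@@H]4C(=O)OC)cc3[C@@H]2C(=O)OC)ccc1OC(=O)C(C)(C)C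
F4 | step 8 | 8-methoxy-6-(4,4,5,5-tetramethyl-1,3,2-dioxaborolan-2-yl)-4H-chromen-4-one | COc1cc(B2OC(C)(C)C(C)(C)O2)cc2c1OC=CC2=O
F5 | step 8 | (8-methoxy-4-oxo-4H-chromen-6-yl)boronic acid | COc1cc(B(O)O)cc2c1OC=CC2=O
F6 | step 8 | (2R)-6-bromo-8-methoxy-2-(8-methoxy-4-oxo-4H-chromen-6-yl)chroman-4-one | COc1cc(cc2c1OC=CC2=O)[C@@H]1Oc2c(OC)cc(Br)cc2C(=O)C1
F7 | step 10 | 4-[(2R,3S)-5-[(2R,3S)-5-bromo-3-(hydroxymethyl)-7-methoxy-2,3-dihydrobenzofuran-2-yl]-3-(hydroxymethyl)-7-methoxy-2,3-dihydrobenzofuran-2-yl]-2-methoxyphenol | COc1cc([C@@H]2Oc3c(OC)cc([C@@H]4Oc5c(OC)cc(Br)cc5[C@H]4CO)cc3[C@H]2CO)ccc1O
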